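The 2H-pyran ring is opened at its O–C(CH3)2 bond, which exposes an ortho-quinone methide (1-oxatriene) of ring A (numbered from the acyl-bearing carbon, C1). In the final step the single unsubstituted carbon of ring A, C5, lying between the free 4-OH and the ketone-chelated 6-OH, condenses with 3-methylbut-2-enal. The resulting oxatriene closes by oxa-6π electrocyclisation onto O4, so one operation forms the C5–C bond, the O–C(CH3)2 bond and the pyran ring. The precursor is a pentasubstituted acylphloroglucinol deoxybenzoin whose 3-prenyl group is delivered para to the chelated hydroxyl by a Claisen–Cope shift of an O-prenyl ether.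

Key step: step 6

Remark: ring A numbering used throughout is C1 (acyl), C2 (OMe), C3 (prenyl), C4 (pyran oxygen), C5 (pyran carbon), C6 (OH); ring B is the 4-hydroxyphenyl ring. The target has no stereocentre; the transient dienones 7 and 8 are racemic.

Step 1
Reactants: 1 5-methoxyresorcinol; 2 4-hydroxyphenylacetic acid
Product: 3 1-(2,4-dihydroxy-6-methoxyphenyl)-2-(4-hydroxyphenyl)ethan-1-one
Conditions: BF3·OEt2 (excess, as solvent), 85 °C; aq. NaOAc work-up
Reagents that add atoms: none
Why: Friedel–Crafts (Nencki-type) acylation by the BF3-activated acid should occur mainly at C4/C6 of 1, the two equivalent positions para to a free hydroxyl and less hindered than C2 between both hydroxyls, giving the 2,4-dihydroxy-6-methoxy ketone, from which the minor 2,6-dihydroxy-4-methoxy isomer is removed by chromatography.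

Step 2
Reactants: 3 1-(2,4-dihydroxy-6-methoxyphenyl)-2-(4-hydroxyphenyl)ethan-1-one
Product: 4 1-[2-hydroxy-6-methoxy-4-(methoxymethoxy)phenyl]-2-[4-(methoxymethoxy)phenyl]ethan-1-one
Conditions: MOMCl (2.3 equiv), iPr2NEt, CH2Cl2–DMF, 0 °C to rt
Reagents that add atoms: chloromethyl methyl ether (MOMCl), COCCl
Why: O-alkylation (acetal formation) of the two unchelated phenols, while the hydroxyl hydrogen-bonded to the ketone is not ionised by the amine base and stays free.

Step 3
Reactants: 4 1-[2-hydroxy-6-methoxy-4-(methoxymethoxy)phenyl]-2-[4-(methoxymethoxy)phenyl]ethan-1-one; 5 1-bromo-3-methylbut-2-ene (prenyl bromide)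
Product: 6 1-{2-methoxy-4-(methoxymethoxy)-6-[(3-methylbut-2-en-1-yl)oxy]phenyl}-2-[4-(methoxymethoxy)phenyl]ethan-1-one
Conditions: K2CO3, acetone, reflux
Reagents that add atoms: none
Why: Williamson etherification of the remaining chelated phenol with the reactive allylic bromide; carbonate is too weak to enolise the benzyl ketone, so C-alkylation is not expected.

Step 4
Reactants: 6 1-{2-methoxy-4-(methoxymethoxy)-6-[(3-methylbut-2-en-1-yl)oxy]phenyl}-2-[4-(methoxymethoxy)phenyl]ethan-1-one
Product: 9 1-[6-hydroxy-2-methoxy-4-(methoxymethoxy)-3-(3-methylbut-2-en-1-yl)phenyl]-2-[4-(methoxymethoxy)phenyl]ethan-1-one, via ortho-dienone 7 (not isolated), via para-dienone 8 (not isolated)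
Conditions: PhNEt2, 200 °C, sealed tube, Ar
Reagents that add atoms: none
Why: Aromatic Claisen rearrangement to C5 gives 7, whose crowded 1,1-dimethylallyl group moves on by a Cope shift to C3 to give 8, which enolises to the phenol (para-Claisen–Cope rearrangement); the two allyl inversions return a linear prenyl group para to the new hydroxyl.

Step 5
Reactants: 9 1-[6-hydroxy-2-methoxy-4-(methoxymethoxy)-3-(3-methylbut-2-en-1-yl)phenyl]-2-[4-(methoxymethoxy)phenyl]ethan-1-one
Product: 10 1-[4,6-dihydroxy-2-methoxy-3-(3-methylbut-2-en-1-yl)phenyl]-2-(4-hydroxyphenyl)ethan-1-one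
Conditions: 3 M HCl, MeOH, rt to 40 °C
Reagents that add atoms: none
Why: Acid-catalysed transacetalisation of both MOM ethers to methanol under mild conditions that should leave the prenyl group untouched.

Step 6
Reactants: 10 1-[4,6-dihydroxy-2-methoxy-3-(3-methylbut-2-en-1-yl)phenyl]-2-(4-hydroxyphenyl)ethan-1-one; 11 3-methylbut-2-enal
Product: 13 1-[5-hydroxy-7-methoxy-2,2-dimethyl-8-(3-methylbut-2-en-1-yl)-2H-chromen-6-yl]-2-(4-hydroxyphenyl)ethan-1-one, via ortho-quinone methide 12 (not isolated)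
Conditions: ethylenediammonium diacetate (20 mol %), xylene, 140 °C
Reagents that add atoms: none
Why: The ammonium acetate converts 11 into an iminium ion that is attacked by C5 of ring A, the only unsubstituted carbon and the nucleophilic terminus of the vinylogous enol O4–C4=C5 (Knoevenagel-type condensation), and loss of the amine gives the (Z)-1-oxatriene 12. Thermal oxa-6π electrocyclisation of 12 (disrotatory six-electron closure) then joins the C4 carbonyl oxygen to the C(CH3)2 terminus, forming the pyran O–C2 bond, and the regained aromaticity of ring A drives the closure. The closest known reaction type is the formal (3+3) chromenylation of resorcinols and 2,4-dihydroxyaryl ketones with 3-methylbut-2-enal. No stereocentre is formed. The selectivity needed is closure at O4 and not at O6: because C2 carries OMe, the ketone can chelate only the 6-OH, which keeps that oxygen as a hydrogen-bonded enol in 12 and leaves O4 as the dienone oxygen. The ring B phenol lacks a second donor and the hindered, chelated benzyl ketone should not compete in the condensation.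

Compound list
1 | 5-methoxyresorcinol (3,5-dihydroxyanisole) | COc1cc(O)cc(O)c1 | starting material
2 | 4-hydroxyphenylacetic acid | OC(=O)Cc1ccc(O)cc1 | starting material
3 | 1-(2,4-dihydroxy-6-methoxyphenyl)-2-(4-hydroxyphenyl)ethan-1-one | COc1cc(O)cc(O)c1C(=O)Cc1ccc(O)cc1 | intermediate
4 | 1-[2-hydroxy-6-methoxy-4-(methoxymethoxy)phenyl]-2-[4-(methoxymethoxy)phenyl]ethan-1-one | COCOc1cc(O)c(C(=O)Cc2ccc(OCOC)cc2)c(OC)c1 | intermediate
5 | 1-bromo-3-methylbut-2-ene (prenyl bromide) | CC(C)=CCBr | starting material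
6 | 1-{2-methoxy-4-(methoxymethoxy)-6-[(3-methylbut-2-en-1-yl)oxy]phenyl}-2-[4-(methoxymethoxy)phenyl]ethan-1-one | COCOc1cc(OCC=C(C)C)c(C(=O)Cc2ccc(OCOC)cc2)c(OC)c1 | intermediate
7 | ortho-dienone: 3-methoxy-5-(methoxymethoxy)-2-{[4-(methoxymethoxy)phenyl]acetyl}-6-(2-methylbut-3-en-2-yl)cyclohexa-2,4-dien-1-one (racemic) | O=C1C(C(=O)Cc2ccc(OCOC)cc2)=C(OC)C=C(OCOC)C1C(C)(C)C=C | intermediate (not isolated)
8 | para-dienone: 3-methoxy-5-(methoxymethoxy)-2-{[4-(methoxymethoxy)phenyl]acetyl}-4-(3-methylbut-2-en-1-yl)cyclohexa-2,5-dien-1-one (racemic) | O=C1C=C(OCOC)C(CC=C(C)C)C(OC)=C1C(=O)Cc1ccc(OCOC)cc1 | intermediate (not isolated)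
9 | 1-[6-hydroxy-2-methoxy-4-(methoxymethoxy)-3-(3-methylbut-2-en-1-yl)phenyl]-2-[4-(methoxymethoxy)phenyl]ethan-1-one | COCOc1cc(O)c(C(=O)Cc2ccc(OCOC)cc2)c(OC)c1CC=C(C)C | intermediate
10 | 1-[4,6-dihydroxy-2-methoxy-3-(3-methylbut-2-en-1-yl)phenyl]-2-(4-hydroxyphenyl)ethan-1-one | COc1c(CC=C(C)C)c(O)cc(O)c1C(=O)Cc1ccc(O)cc1 | intermediate
11 | 3-methylbut-2-enal | CC(C)=CC=O | starting material
12 | ortho-quinone methide: (6Z)-5-hydroxy-4-[(4-hydroxyphenyl)acetyl]-3-methoxy-2-(3-methylbut-2-en-1-yl)-6-(3-methylbut-2-en-1-ylidene)cyclohexa-2,4-dien-1-one | COC1=C(CC=C(C)C)C(=O)/C(=C\C=C(C)C)C(O)=C1C(=O)Cc1ccc(O)cc1 | intermediate (not isolated)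
13 | 1-[5-hydroxy-7-methoxy-2,2-dimethyl-8-(3-methylbut-2-en-1-yl)-2H-chromen-6-yl]-2-(4-hydroxyphenyl)ethan-1-one | COc1c(CC=C(C)C)c2c(c(O)c1C(=O)Cc1ccc(O)cc1)C=CC(C)(C)O2 | target

Total step count: 6. Longest linear sequence: 6 steps (1 to 13).

Steps most likely to fail

Step 6. The electrocyclisation could close onto the chelated O6 instead of O4, and the iminium ion could instead condense at the benzylic methylene of the ketone or oligomerise the enal. The fallback avoids the aldehyde and sets out from 10. The most acidic phenol, the 4-OH para to the ketone, is alkylated with one equivalent of 3-chloro-3-methylbut-1-yne (DBU, 1 equiv, CuCl2 cat., MeCN, 0 °C). This gives 1-{6-hydroxy-2-methoxy-3-(3-methylbut-2-en-1-yl)-4-[(2-methylbut-3-yn-2-yl)oxy]phenyl}-2-(4-hydroxyphenyl)ethan-1-one F1. Heating F1 in xylene at 140 °C should trigger a propargyl Claisen rearrangement to C5, the only free ortho position, followed by a 1,5-hydrogen shift and the same oxa-6π closure. The fallback comes back to the route at 13.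

Step 4. The rearrangement could stop at the ortho stage if dienone 7 enolises before the Cope shift, or the prenyl group could be lost by ether cleavage at 200 °C. The fallback blocks both ortho positions first, sets out from 3 and comes back at 13.
- Condensation of 3 with 11 (ethylenediammonium diacetate, xylene, 140 °C) at the carbon between the two hydroxyls should give 1-(5-hydroxy-7-methoxy-2,2-dimethyl-2H-chromen-6-yl)-2-(4-hydroxyphenyl)ethan-1-one F2.
- MOMCl/iPr2NEt protects only the ring B phenol, giving 1-(5-hydroxy-7-methoxy-2,2-dimethyl-2H-chromen-6-yl)-2-[4-(methoxymethoxy)phenyl]ethan-1-one F3.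
- 5 with K2CO3 in acetone gives the prenyl ether 1-{7-methoxy-2,2-dimethyl-5-[(3-methylbut-2-en-1-yl)oxy]-2H-chromen-6-yl}-2-[4-(methoxymethoxy)phenyl]ethan-1-one F4.
- In PhNEt2 at 190 °C the ortho-dienone of F4 has no hydrogen to lose and must undergo the Cope shift, giving 1-[5-hydroxy-7-methoxy-2,2-dimethyl-8-(3-methylbut-2-en-1-yl)-2H-chromen-6-yl]-2-[4-(methoxymethoxy)phenyl]ethan-1-one F5.
- HCl in MeOH removes the MOM group to give 13.

Step 1. Acylation could occur to a large extent between the two hydroxyls of 1, and the regioisomers could be hard to separate. The fallback fixes the oxygen pattern on an isoflavone template, sets out from 2 and comes back at 4.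
- 2 is acylated onto phloroglucinol (Oc1cc(O)cc(O)c1) with BF3·OEt2, giving the symmetric ketone 2-(4-hydroxyphenyl)-1-(2,4,6-trihydroxyphenyl)ethan-1-one F6.
- F6 is closed in the same pot with DMF/MeSO2Cl to genistein F7, which is also an inexpensive article of commerce.
- MOMCl/iPr2NEt gives 5-hydroxy-7-(methoxymethoxy)-3-[4-(methoxymethoxy)phenyl]-4H-chromen-4-one F8.
- MeI/K2CO3 in DMF methylates the chelated hydroxyl, giving 5-methoxy-7-(methoxymethoxy)-3-[4-(methoxymethoxy)phenyl]-4H-chromen-4-one F9.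
- KOH in aqueous EtOH at reflux opens the pyranone ring with loss of the C2 carbon as formate and delivers 4 as a single regioisomer.

Further compounds
F1 | step 6 | 1-{6-hydroxy-2-methoxy-3-(3-methylbut-2-en-1-yl)-4-[(2-methylbut-3-yn-2-yl)oxy]phenyl}-2-(4-hydroxyphenyl)ethan-1-one | COc1c(CC=C(C)C)c(OC(C)(C)C#C)cc(O)c1C(=O)Cc1ccc(O)cc1
F2 | step 4 | 1-(5-hydroxy-7-methoxy-2,2-dimethyl-2H-chromen-6-yl)-2-(4-hydroxyphenyl)ethan-1-one | COc1cc2c(c(O)c1C(=O)Cc1ccc(O)cc1)C=CC(C)(C)O2
F3 | step 4 | 1-(5-hydroxy-7-methoxy-2,2-dimethyl-2H-chromen-6-yl)-2-[4-(methoxymethoxy)phenyl]ethan-1-one | COc1cc2c(c(O)c1C(=O)Cc1ccc(OCOC)cc1)C=CC(C)(C)O2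
F4 | step 4 | 1-{7-methoxy-2,2-dimethyl-5-[(3-methylbut-2-en-1-yl)oxy]-2H-chromen-6-yl}-2-[4-(methoxymethoxy)phenyl]ethan-1-one | COc1cc2c(c(OCC=C(C)C)c1C(=O)Cc1ccc(OCOC)cc1)C=CC(C)(C)O2
F5 | step 4 | 1-[5-hydroxy-7-methoxy-2,2-dimethyl-8-(3-methylbut-2-en-1-yl)-2H-chromen-6-yl]-2-[4-(methoxymethoxy)phenyl]ethan-1-one | COc1c(CC=C(C)C)c2c(c(O)c1C(=O)Cc1ccc(OCOC)cc1)C=CC(C)(C)O2
F6 | step 1 | 2-(4-hydroxyphenyl)-1-(2,4,6-trihydroxyphenyl)ethan-1-one | O=C(Cc1ccc(O)cc1)c1c(O)cc(O)cc1O
F7 | step 1 | genistein (5,7-dihydroxy-3-(4-hydroxyphenyl)-4H-chromen-4-one) | O=c1c(-c2ccc(O)cc2)coc2cc(O)cc(O)c12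
F8 | step 1 | 5-hydroxy-7-(methoxymethoxy)-3-[4-(methoxymethoxy)phenyl]-4H-chromen-4-one | COCOc1ccc(-c2coc3cc(OCOC)cc(O)c3c2=O)cc1
F9 | step 1 | 5-methoxy-7-(methoxymethoxy)-3-[4-(methoxymethoxy)phenyl]-4H-chromen-4-one | COCOc1ccc(-c2coc3cc(OCOC)cc(OC)c3c2=O)cc1
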